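The route rests on cutting the O1–C2 bond of the 2,2-dimethylchroman fused to ring A. The feature exploited is the 3-methylbut-2-enyl chain on C3′ of the acylphloroglucinol ring A, whose alkene carbon C3″ lies within reach of the neighbouring C4′ hydroxyl (para to the ketone). Acid-mediated Markovnikov hydroalkoxylation joins that oxygen to C3″ and closes the pyran ring in one operation. The precursor is the open dihydrochalcone: ring A as a free 3′-prenyl triol, ring B as an ortho-prenyl phenol masked as its TIPS ether so that only ring A can cyclise. Both prenyl groups are installed regiospecifically beforehand, and the two rings are joined by an aryllithium–Weinreb amide coupling.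

Key step: step 8

Remark: ring A atoms are labelled C1′–C6′ from the acyl-bearing carbon and the ring A prenyl carbons C1″–C3″ from the ring; the target is achiral, and the aryl TIPS ether is assumed to tolerate methanolic HCl at room temperature, as aryl triisopropylsilyl ethers generally do.

Step 1
Reactants: 1 methyl 3-(4-hydroxyphenyl)propanoate; 2 prenyl bromide (1-bromo-3-methylbut-2-ene)
Product: 4 methyl 3-[4-hydroxy-3-(3-methylbut-2-enyl)phenyl]propanoate, via sodium phenoxide 3 (not isolated)
Conditions: NaH (1.0 equiv), toluene, 0 °C → rt; then prenyl bromide, rt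
Reagents that add atoms: none
Why: Ortho C-alkylation of a phenoxide, in which the tightly ion-paired sodium phenoxide in a non-polar solvent should be alkylated at the ring carbon next to oxygen by SN2 attack on the primary allylic bromide (prenyl group unrearranged), the para position being blocked by the propanoate chain.

Step 2
Reactants: 4 methyl 3-[4-hydroxy-3-(3-methylbut-2-enyl)phenyl]propanoate
Product: 5 methyl 3-[3-(3-methylbut-2-enyl)-4-(triisopropylsilyloxy)phenyl]propanoate
Conditions: TIPSCl, imidazole, DMF, rt
Reagents that add atoms: chlorotriisopropylsilane (TIPSCl), CC(C)[Si](Cl)(C(C)C)C(C)C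
Why: Imidazole-promoted silylation of a phenol gives a bulky aryl silyl ether that cannot quench the aryllithium of step 6 and cannot trap the ring B prenyl cation in step 8.

Step 3
Reactants: 5 methyl 3-[3-(3-methylbut-2-enyl)-4-(triisopropylsilyloxy)phenyl]propanoate
Product: 6 N-methoxy-N-methyl-3-[3-(3-methylbut-2-enyl)-4-(triisopropylsilyloxy)phenyl]propanamide
Conditions: MeNHOMe·HCl, iPrMgCl, THF, −20 → 0 °C; aq. NH4Cl
Reagents that add atoms: N,O-dimethylhydroxylamine hydrochloride, CNOC.Cl
Why: Direct ester-to-Weinreb-amide conversion by acyl substitution with the chloromagnesium amide made in the flask, under conditions to which the aryl silyl ether and the trisubstituted alkene are inert.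

Step 4
Reactants: 7 phloroglucinol
Product: 8 1,3,5-tris(methoxymethoxy)benzene
Conditions: MOMCl, iPr2NEt, DMF, 0 °C → rt
Reagents that add atoms: chloromethyl methyl ether (MOMCl), COCCl
Why: Williamson-type O-alkylation of the three phenols by the hard electrophile MOMCl installs acetal ethers that later direct both lithiations.

Step 5
Reactants: 8 1,3,5-tris(methoxymethoxy)benzene; 2 prenyl bromide
Product: 10 1,3,5-tris(methoxymethoxy)-2-(3-methylbut-2-enyl)benzene, via aryllithium 9 (not isolated)
Conditions: n-BuLi, THF, 0 °C; then prenyl bromide, −78 °C → rt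
Reagents that add atoms: none
Why: Directed ortho-metalation removes a ring proton flanked by two OMOM groups and SN2 alkylation of the aryllithium by the primary allylic bromide places the ring A prenyl group on carbon, avoiding the O- versus C- and mono- versus bis-alkylation problems of prenylating a free acylphloroglucinol.

Step 6
Reactants: 10 1,3,5-tris(methoxymethoxy)-2-(3-methylbut-2-enyl)benzene; 6 N-methoxy-N-methyl-3-[3-(3-methylbut-2-enyl)-4-(triisopropylsilyloxy)phenyl]propanamide
Product: 13 1-[2,4,6-tris(methoxymethoxy)-3-(3-methylbut-2-enyl)phenyl]-3-[3-(3-methylbut-2-enyl)-4-(triisopropylsilyloxy)phenyl]propan-1-one, via aryllithium 11 (not isolated), via lithium hemiaminal 12 (not isolated)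
Conditions: n-BuLi, THF, 0 °C; then 6, −78 → 0 °C; aq. NH4Cl
Reagents that add atoms: none
Why: A second directed ortho-metalation at one of the two symmetry-equivalent ring positions between two OMOM groups (kinetically preferred over the benzylic-allylic CH2) followed by Weinreb ketone synthesis, the chelated tetrahedral adduct preventing over-addition until work-up releases the ketone.

Step 7
Reactants: 13 1-[2,4,6-tris(methoxymethoxy)-3-(3-methylbut-2-enyl)phenyl]-3-[3-(3-methylbut-2-enyl)-4-(triisopropylsilyloxy)phenyl]propan-1-one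
Product: 14 1-[2,4,6-trihydroxy-3-(3-methylbut-2-enyl)phenyl]-3-[3-(3-methylbut-2-enyl)-4-(triisopropylsilyloxy)phenyl]propan-1-one
Conditions: conc. HCl (cat.), MeOH, rt
Reagents that add atoms: none
Why: Acid-catalysed acetal exchange with methanol cleaves the three aryl MOM ethers as dimethoxymethane, while the methanol-levelled acid at room temperature should protonate the trisubstituted alkenes too slowly to matter and leaves the aryl TIPS ether intact.

Step 8
Reactants: 14 1-[2,4,6-trihydroxy-3-(3-methylbut-2-enyl)phenyl]-3-[3-(3-methylbut-2-enyl)-4-(triisopropylsilyloxy)phenyl]propan-1-one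
Product: 15 1-(5,7-dihydroxy-2,2-dimethyl-3,4-dihydro-2H-chromen-6-yl)-3-[3-(3-methylbut-2-enyl)-4-(triisopropylsilyloxy)phenyl]propan-1-one
Conditions: p-TsOH·H2O (10 mol %), toluene, rt → 40 °C
Reagents that add atoms: none
Why: Markovnikov protonation of the ring A prenyl alkene at C2″ gives a tertiary cation at C3″ (the future C2 of the chroman), which is captured by a lone pair of the C4′ hydroxyl to form the O1–C2 bond, and loss of the proton regenerates the acid. The closest known reaction type is the acid-catalysed cyclisation of ortho-prenylphenols to 2,2-dimethylchromans, an intramolecular alkene hydroalkoxylation. The pyran ring closes in a 6-endo-trig mode with respect to the alkene, and no stereocentre arises because the new quaternary carbon carries two methyl groups. Two selectivities are needed: O4′ over O2′, and the ring A prenyl group over the ring B prenyl group. The first rests on the C2′ hydroxyl, wedged between the acyl and prenyl groups, being the one expected to hold the hydrogen bond to the ketone in the non-polar medium, which leaves the unhindered, unchelated C4′ hydroxyl as the available nucleophile. The second is secured by the TIPS ether, which leaves the ring B cation without an internal oxygen trap, so that its protonation should merely be reversible under these mild conditions.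

Step 9
Reactants: 15 1-(5,7-dihydroxy-2,2-dimethyl-3,4-dihydro-2H-chromen-6-yl)-3-[3-(3-methylbut-2-enyl)-4-(triisopropylsilyloxy)phenyl]propan-1-one
Product: 16 1-(5,7-dihydroxy-2,2-dimethyl-3,4-dihydro-2H-chromen-6-yl)-3-[4-hydroxy-3-(3-methylbut-2-enyl)phenyl]propan-1-one (CNP0080516.0)
Conditions: TBAF, AcOH, THF, 0 °C → rt
Reagents that add atoms: none
Why: Fluoride-induced cleavage of the aryl silyl ether, driven by Si–F bond formation and buffered with acetic acid so that the acidic acylphloroglucinol stays protonated, touches neither the chroman ether, the ketone nor the prenyl alkene.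

Compound list
1 | methyl 3-(4-hydroxyphenyl)propanoate | COC(=O)CCc1ccc(O)cc1 | starting material
2 | prenyl bromide (1-bromo-3-methylbut-2-ene) | CC(C)=CCBr | starting material
3 | sodium 4-(3-methoxy-3-oxopropyl)phenoxide | COC(=O)CCc1ccc([O-])cc1.[Na+] | intermediate (not isolated)
4 | methyl 3-[4-hydroxy-3-(3-methylbut-2-enyl)phenyl]propanoate | COC(=O)CCc1ccc(O)c(CC=C(C)C)c1 | intermediate
5 | methyl 3-[3-(3-methylbut-2-enyl)-4-(triisopropylsilyloxy)phenyl]propanoate | COC(=O)CCc1ccc(O[Si](C(C)C)(C(C)C)C(C)C)c(CC=C(C)C)c1 | intermediate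
6 | N-methoxy-N-methyl-3-[3-(3-methylbut-2-enyl)-4-(triisopropylsilyloxy)phenyl]propanamide | CON(C)C(=O)CCc1ccc(O[Si](C(C)C)(C(C)C)C(C)C)c(CC=C(C)C)c1 | intermediate
7 | phloroglucinol (benzene-1,3,5-triol) | Oc1cc(O)cc(O)c1 | starting material
8 | 1,3,5-tris(methoxymethoxy)benzene | COCOc1cc(OCOC)cc(OCOC)c1 | intermediate
9 | [2,4,6-tris(methoxymethoxy)phenyl]lithium | [Li]c1c(OCOC)cc(OCOC)cc1OCOC | intermediate (not isolated)
10 | 1,3,5-tris(methoxymethoxy)-2-(3-methylbut-2-enyl)benzene | COCOc1cc(OCOC)c(CC=C(C)C)c(OCOC)c1 | intermediate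
11 | [2,4,6-tris(methoxymethoxy)-3-(3-methylbut-2-enyl)phenyl]lithium | [Li]c1c(OCOC)cc(OCOC)c(CC=C(C)C)c1OCOC | intermediate (not isolated)
12 | lithium hemiaminal (tetrahedral adduct of 11 and 6, O-lithiated) | CON(C)C(O[Li])(CCc1ccc(O[Si](C(C)C)(C(C)C)C(C)C)c(CC=C(C)C)c1)c1c(OCOC)cc(OCOC)c(CC=C(C)C)c1OCOC | intermediate (not isolated)
13 | 1-[2,4,6-tris(methoxymethoxy)-3-(3-methylbut-2-enyl)phenyl]-3-[3-(3-methylbut-2-enyl)-4-(triisopropylsilyloxy)phenyl]propan-1-one | COCOc1cc(OCOC)c(CC=C(C)C)c(OCOC)c1C(=O)CCc1ccc(O[Si](C(C)C)(C(C)C)C(C)C)c(CC=C(C)C)c1 | intermediate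
14 | 1-[2,4,6-trihydroxy-3-(3-methylbut-2-enyl)phenyl]-3-[3-(3-methylbut-2-enyl)-4-(triisopropylsilyloxy)phenyl]propan-1-one | CC(C)=CCc1cc(CCC(=O)c2c(O)cc(O)c(CC=C(C)C)c2O)ccc1O[Si](C(C)C)(C(C)C)C(C)C | intermediate (key-step precursor)
15 | 1-(5,7-dihydroxy-2,2-dimethyl-3,4-dihydro-2H-chromen-6-yl)-3-[3-(3-methylbut-2-enyl)-4-(triisopropylsilyloxy)phenyl]propan-1-one | CC(C)=CCc1cc(CCC(=O)c2c(O)cc3OC(C)(C)CCc3c2O)ccc1O[Si](C(C)C)(C(C)C)C(C)C | intermediate (key-step product)
16 | 1-(5,7-dihydroxy-2,2-dimethyl-3,4-dihydro-2H-chromen-6-yl)-3-[4-hydroxy-3-(3-methylbut-2-enyl)phenyl]propan-1-one | CC(C)=CCc1cc(CCC(=O)c2c(O)cc3c(c2O)CCC(C)(C)O3)ccc1O | target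

Total step count: 9. Longest linear sequence: 7 steps (steps 1, 2, 3, 6, 7, 8, 9); the ring A branch (steps 4 and 5) joins at step 6.

Steps most likely to fail

The step most at risk is step 8. The ring closure may lose site-selectivity between the two hydroxyls that flank the ring A prenyl group, since closure onto O2′ would give the angular 8-acyl chroman. Prolonged acid exposure may also isomerise the ring B alkene. The fallback closes the pyran before the acyl group is present, so that the two flanking oxygens are equivalent. Setting out from 10, HCl in methanol at 50 °C would remove the three MOM groups to give 2-(3-methylbut-2-enyl)benzene-1,3,5-triol F1; any early ring closure here is harmless. p-TsOH in toluene would then cyclise it to 2,2-dimethylchroman-5,7-diol F2, the only chroman possible by symmetry. MOMCl and iPr2NEt would give 5,7-bis(methoxymethoxy)-2,2-dimethylchroman F3. n-BuLi should remove the C6 proton, the only one lying between two OMOM groups, to give the C6 aryllithium F4. Its addition to Weinreb amide 6 would pass through the lithium hemiaminal F5 and give, on work-up, the bis-MOM ketone 1-[5,7-bis(methoxymethoxy)-2,2-dimethylchroman-6-yl]-3-[3-(3-methylbut-2-enyl)-4-(triisopropylsilyloxy)phenyl]propan-1-one F6. Methanolic HCl at room temperature would remove the two MOM groups and return the route at 15.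

Second is step 7. The acid needed for acetal cleavage may trigger premature and uncontrolled ring closure: the two MOM groups ortho to the ketone leave first and expose O2′ beside the prenyl group before O4′ is free. It may also add HCl or methanol across the alkenes. The fallback removes the MOM groups before ring A carries a prenyl group. Setting out from 8 and 6, aryllithium 9 (made as in step 5) would add to 6 through the lithium hemiaminal F7 to give 1-[2,4,6-tris(methoxymethoxy)phenyl]-3-[3-(3-methylbut-2-enyl)-4-(triisopropylsilyloxy)phenyl]propan-1-one F8. Methanolic HCl would then give 1-(2,4,6-trihydroxyphenyl)-3-[3-(3-methylbut-2-enyl)-4-(triisopropylsilyloxy)phenyl]propan-1-one F9, with no alkene next to a free hydroxyl. Mono-C-prenylation of the acylphloroglucinol with prenyl bromide 2 and DBU in THF would rejoin the route at 14, at the cost of the separation from O-alkylated and bis-alkylated material that this classical alkylation entails.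

Third is step 6. The hindered, strongly basic aryllithium may enolise the Weinreb amide instead of adding to it, so that conversion stalls. The fallback uses a more electrophilic partner and restores the ketone by oxidation. Setting out from 5, half-reduction with i-Bu2AlH in CH2Cl2 at −78 °C would give 3-[3-(3-methylbut-2-enyl)-4-(triisopropylsilyloxy)phenyl]propanal F10. Aryllithium 11 would add to it to form the lithium alkoxide F11 and, after aqueous NH4Cl, the racemic alcohol 1-[2,4,6-tris(methoxymethoxy)-3-(3-methylbut-2-enyl)phenyl]-3-[3-(3-methylbut-2-enyl)-4-(triisopropylsilyloxy)phenyl]propan-1-ol F12. Oxidation with Dess–Martin periodinane in CH2Cl2 would rejoin the route at 13; the carbinol stereocentre is lost there, so its configuration is irrelevant.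

Further compounds
F1 | step 8 | 2-(3-methylbut-2-enyl)benzene-1,3,5-triol | CC(C)=CCc1c(O)cc(O)cc1O
F2 | step 8 | 2,2-dimethylchroman-5,7-diol | CC1(C)CCc2c(O)cc(O)cc2O1
F3 | step 8 | 5,7-bis(methoxymethoxy)-2,2-dimethylchroman | COCOc1cc(OCOC)c2CCC(C)(C)Oc2c1
F4 | step 8 | [5,7-bis(methoxymethoxy)-2,2-dimethylchroman-6-yl]lithium | COCOc1cc2OC(C)(C)CCc2c(OCOC)c1[Li]
F5 | step 8 | lithium hemiaminal (tetrahedral adduct of F4 and 6, O-lithiated) | CON(C)C(O[Li])(CCc1ccc(O[Si](C(C)C)(C(C)C)C(C)C)c(CC=C(C)C)c1)c1c(OCOC)cc2OC(C)(C)CCc2c1OCOC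
F6 | step 8 | 1-[5,7-bis(methoxymethoxy)-2,2-dimethylchroman-6-yl]-3-[3-(3-methylbut-2-enyl)-4-(triisopropylsilyloxy)phenyl]propan-1-one | COCOc1cc2OC(C)(C)CCc2c(OCOC)c1C(=O)CCc1ccc(O[Si](C(C)C)(C(C)C)C(C)C)c(CC=C(C)C)c1
F7 | step 7 | lithium hemiaminal (tetrahedral adduct of 9 and 6, O-lithiated) | CON(C)C(O[Li])(CCc1ccc(O[Si](C(C)C)(C(C)C)C(C)C)c(CC=C(C)C)c1)c1c(OCOC)cc(OCOC)cc1OCOC
F8 | step 7 | 1-[2,4,6-tris(methoxymethoxy)phenyl]-3-[3-(3-methylbut-2-enyl)-4-(triisopropylsilyloxy)phenyl]propan-1-one | COCOc1cc(OCOC)c(C(=O)CCc2ccc(O[Si](C(C)C)(C(C)C)C(C)C)c(CC=C(C)C)c2)c(OCOC)c1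
F9 | step 7 | 1-(2,4,6-trihydroxyphenyl)-3-[3-(3-methylbut-2-enyl)-4-(triisopropylsilyloxy)phenyl]propan-1-one | CC(C)=CCc1cc(CCC(=O)c2c(O)cc(O)cc2O)ccc1O[Si](C(C)C)(C(C)C)C(C)C
F10 | step 6 | 3-[3-(3-methylbut-2-enyl)-4-(triisopropylsilyloxy)phenyl]propanal | O=CCCc1ccc(O[Si](C(C)C)(C(C)C)C(C)C)c(CC=C(C)C)c1
F11 | step 6 | lithium alkoxide of F12 (adduct of 11 and F10) | [Li]OC(CCc1ccc(O[Si](C(C)C)(C(C)C)C(C)C)c(CC=C(C)C)c1)c1c(OCOC)cc(OCOC)c(CC=C(C)C)c1OCOC
F12 | step 6 | racemic 1-[2,4,6-tris(methoxymethoxy)-3-(3-methylbut-2-enyl)phenyl]-3-[3-(3-methylbut-2-enyl)-4-(triisopropylsilyloxy)phenyl]propan-1-ol | OC(CCc1ccc(O[Si](C(C)C)(C(C)C)C(C)C)c(CC=C(C)C)c1)c1c(OCOC)cc(OCOC)c(CC=C(C)C)c1OCOC
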